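**Retrosynthetic overview**
- Last bond formed: the aryl–O–CH2 ether, joining 7-hydroxy-8-methoxycoumarin to a fully elaborated, unprotected (2R,3R,5R)-epoxy diol.
- Oxirane (both C–O bonds, two stereocentres): titanium/D-tartrate epoxidation of (2E,5R)-3,7-dimethylocta-2,6-diene-1,5-diol.
- Diol: syn methylalumination and hydroxymethylation of a terminal alkyne. The carbinol stereocentre comes from a catalytic asymmetric propargylation of prenal.
- Coumarin: Pechmann-type annulation of 2-methoxyresorcinol with ethyl propiolate.
- Ring order: the pyranone ring of the coumarin first (own branch), the oxirane second, union of the two halves last.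

Assumption: the target is taken exactly as drawn, i.e. (2′R,3′R,5′R) in geranyl numbering; building blocks are numbered, small atom-transfer reagents (Me3Al, formaldehyde, t-BuOOH) are not.

**Step 1**
Reactants: 1 2-methoxybenzene-1,3-diol (2-methoxyresorcinol); 2 ethyl propiolate
Product: 3 7-hydroxy-8-methoxy-2H-chromen-2-one (hydrangetin)
Conditions: ZnCl2 (1.0 equiv), 1,4-dioxane, 95 °C
Reagents that add atoms: none
Why: Pechmann-type condensation (hydroarylation of the propiolate para to one hydroxyl, then lactonisation with the other); the symmetry of 1 allows only one regioisomer and no stereocentre is formed.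

**Step 2**
Reactants: 4 3-methylbut-2-enal (prenal); 5 4,4,5,5-tetramethyl-2-(propa-1,2-dien-1-yl)-1,3,2-dioxaborolane (allenylboronic acid pinacol ester)
Product: 6 (4R)-6-methylhept-5-en-1-yn-4-ol
Conditions: (R)-3,3′-bis(2,4,6-triisopropylphenyl)-1,1′-binaphthalene-2,2′-diyl hydrogen phosphate [(R)-TRIP] (10 mol %), 4 Å MS, toluene, −20 °C; aq. NaHCO3
Reagents that add atoms: none
Why: Chiral phosphoric acid-catalysed propargylation (SE2′ transfer from the allenylboronate through a closed six-membered transition state); the (R)-acid directs Re-face attack on the aldehyde, as in the aryl and alkenyl aldehyde series, which sets the carbinol carbon as R.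

**Step 3**
Reactants: 6 (4R)-6-methylhept-5-en-1-yn-4-ol
Product: 9 (2E,5R)-3,7-dimethylocta-2,6-diene-1,5-diol, via alkenyldimethylalane 7 (not isolated), via lithium alkenylalanate 8 (not isolated)
Conditions: Me3Al (3.0 equiv), Cp2ZrCl2 (0.3 equiv), CH2Cl2, 0 to 23 °C; evaporate volatiles; n-BuLi (1.1 equiv), THF–hexane, −78 °C; (CH2O)n, −78 to 23 °C; aq. KNaC4H4O6
Reagents that add atoms: trimethylaluminium, C[Al](C)C; formaldehyde (as paraformaldehyde), C=O
Why: Negishi zirconium-catalysed carboalumination adds methyl and aluminium syn across the terminal alkyne with methyl on the internal carbon, and the alanate then attacks formaldehyde with retention to give the E-trisubstituted allylic alcohol, as in the known conversion of 6-methylhept-5-en-1-yne into geraniol; the carbinol stereocentre is untouched.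

**Step 4**
Reactants: 9 (2E,5R)-3,7-dimethylocta-2,6-diene-1,5-diol
Product: 10 (2R)-1-[(2R,3R)-3-(hydroxymethyl)-2-methyloxiran-2-yl]-4-methylpent-3-en-2-ol
Conditions: Ti(OiPr)4 (0.2 equiv), diisopropyl D-(−)-tartrate (0.26 equiv), t-BuOOH (2.0 equiv, in decane), 4 Å MS, CH2Cl2, −25 °C
Reagents that add atoms: tert-butyl hydroperoxide, CC(C)(C)OO
Why: Katsuki–Sharpless asymmetric epoxidation, in which the primary allylic alcohol binds the titanium–tartrate dimer and the D-tartrate delivers oxygen to the face giving the (2R,3R)-oxirane (L-tartrate gives (2S,3S)-epoxygeraniol); the secondary allylic alcohol with its cis-methyl group suffers A(1,3) strain in the loaded complex and is left alone, and reagent control turns the minor C5 enantiomer into a separable diastereomer.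

**Step 5**
Reactants: 10 (2R)-1-[(2R,3R)-3-(hydroxymethyl)-2-methyloxiran-2-yl]-4-methylpent-3-en-2-ol; 3 7-hydroxy-8-methoxy-2H-chromen-2-one
Product: 12 7-{[(2R,3R)-3-[(2R)-2-hydroxy-4-methylpent-3-en-1-yl]-3-methyloxiran-2-yl]methoxy}-8-methoxy-2H-chromen-2-one (CNP0223665.1), via epoxyalkyl pyridine-2-sulfonate 11 (not isolated)
Conditions: 2-pyridinesulfonyl fluoride (1.05 equiv), DBU (1.2 equiv), MeCN, 0 °C, 45 min; then 3 (1.1 equiv), DBU (1.2 equiv), 0 to 40 °C
Reagents that add atoms: none
Why: Proposed new method: a one-flask deoxy-aryloxylation in which the sulfonyl fluoride/DBU pair, known to turn alcohols into alkyl 2-pyridinesulfonates on the way to alkyl fluorides, is diverted to C–O bond formation: the unhindered primary epoxy carbinol of 10 is sulfonylated faster than the hindered secondary allylic alcohol to give 11, the released fluoride is held as poorly nucleophilic DBU hydrofluoride, and the DBU-H+ salt of 3 (pKa about 7.5) displaces the sulfonate at the CH2 carbon by SN2 without touching any stereocentre (ring closure of the free hydroxyl onto that carbon is geometrically impossible across the trans-oxirane, and no alkoxide is present to start a Payne rearrangement); the closest known reaction types are sulfonyl fluoride deoxyfluorination and the Williamson etherification of glycidyl arenesulfonates with phenoxides.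

**Compound list**
1 | 2-methoxybenzene-1,3-diol (2-methoxyresorcinol) | COc1c(O)cccc1O | starting material
2 | ethyl prop-2-ynoate (ethyl propiolate) | CCOC(=O)C#C | starting material
3 | 7-hydroxy-8-methoxy-2H-chromen-2-one (hydrangetin) | COc1c(O)ccc2ccc(=O)oc12 | intermediate
4 | 3-methylbut-2-enal (prenal) | CC(C)=CC=O | starting material
5 | 4,4,5,5-tetramethyl-2-(propa-1,2-dien-1-yl)-1,3,2-dioxaborolane | C=C=CB1OC(C)(C)C(C)(C)O1 | starting material
6 | (4R)-6-methylhept-5-en-1-yn-4-ol | C#CC[C@@H](O)C=C(C)C | intermediate
7 | [(1E,4R)-4-(dimethylalumanyloxy)-2,6-dimethylhepta-1,5-dien-1-yl]dimethylalumane | C[Al](C)/C=C(\C)C[C@@H](O[Al](C)C)C=C(C)C | intermediate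
8 | lithium butyl[(1E,4R)-4-(dimethylalumanyloxy)-2,6-dimethylhepta-1,5-dien-1-yl]dimethylaluminate | [Li+].CCCC[Al-](C)(C)/C=C(\C)C[C@@H](O[Al](C)C)C=C(C)C | intermediate
9 | (2E,5R)-3,7-dimethylocta-2,6-diene-1,5-diol | OC/C=C(\C)C[C@@H](O)C=C(C)C | intermediate
10 | (2R)-1-[(2R,3R)-3-(hydroxymethyl)-2-methyloxiran-2-yl]-4-methylpent-3-en-2-ol | OC[C@H]1O[C@]1(C)C[C@@H](O)C=C(C)C | intermediate
11 | [(2R,3R)-3-[(2R)-2-hydroxy-4-methylpent-3-en-1-yl]-3-methyloxiran-2-yl]methyl pyridine-2-sulfonate | O=S(=O)(OC[C@H]1O[C@]1(C)C[C@@H](O)C=C(C)C)c1ccccn1 | intermediate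
12 | 7-{[(2R,3R)-3-[(2R)-2-hydroxy-4-methylpent-3-en-1-yl]-3-methyloxiran-2-yl]methoxy}-8-methoxy-2H-chromen-2-one | COc1c(OC[C@H]2O[C@]2(C)C[C@@H](O)C=C(C)C)ccc2ccc(=O)oc12 | target

**Totals**
Total step count: 5. Longest linear sequence: 4 steps (steps 2 to 5, from prenal 4); step 1 is a one-step side branch.

**Three steps most likely to fail**

Step 5 (the proposed new coupling). The risks are sulfonylation of the secondary allylic alcohol and fluoride competing with the aryloxide. Fallback, known chemistry with a different activation mode: Mitsunobu etherification. It sets out from 10 (with 3), uses PPh3 and diisopropyl azodicarboxylate in THF at 0 °C, and arrives directly at 12. The alcohol is activated as an alkoxyphosphonium ion, the acidic coumarinol is a good pronucleophile, and Mitsunobu aryl ether formation from 2,3-epoxy alcohols is established. New compounds on the way: none F0.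

Step 3. The free, ionisable allylic aluminium alkoxide must survive the Lewis-acidic Me3Al/Cp2ZrCl2 medium, and the alanate must transfer the alkenyl group cleanly. Fallback, the propargylic alcohol route to E-trisubstituted allylic alcohols: it sets out from 6 and comes back at 9. The dilithio derivative of 6 (n-BuLi, 2.2 equiv, THF, −78 °C) is hydroxymethylated with (CH2O)n to (5R)-7-methyloct-6-en-2-yne-1,5-diol F1. Trans-hydroalumination with NaAlH2(OCH2CH2OMe)2 (both alkoxides direct aluminium to C3) and iodination at −78 °C give (2Z,5R)-3-iodo-7-methylocta-2,6-diene-1,5-diol F2. Me2CuLi in Et2O at 0 °C replaces iodide by methyl with retention and gives 9.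

Step 2. Enantioselectivity with a β,β-disubstituted enal is not assured, and 6 is volatile. Fallback, a vinylogous Mukaiyama aldol route that avoids the alkyne altogether: it sets out from 4 and comes back at 9, replacing steps 2 and 3. Commercial methyl 3-methylbut-2-enoate is converted with LiN(i-Pr)2 and t-BuMe2SiCl (THF, −78 °C) into tert-butyl[(1-methoxy-3-methylbuta-1,3-dien-1-yl)oxy]dimethylsilane F3. Its γ-selective addition to 4 with SiCl4 and 2 mol % of N,N′-bis[(11bR)-3,5-dimethyl-4-oxido-3,5-dihydro-4H-dinaphtho[2,1-d:1′,2′-f][1,3,2]diazaphosphepin-4-yl]-N,N′-dimethylpentane-1,5-diamine (CH2Cl2, −78 °C, Re-face addition through an open transition state) gives methyl (2E,5R)-5-hydroxy-3,7-dimethylocta-2,6-dienoate F4. Reduction with i-Bu2AlH (CH2Cl2, −78 °C) gives 9.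

**Further compounds**
F0 | step 5 | none | none
F1 | step 3 | (5R)-7-methyloct-6-en-2-yne-1,5-diol | OCC#CC[C@@H](O)C=C(C)C
F2 | step 3 | (2Z,5R)-3-iodo-7-methylocta-2,6-diene-1,5-diol | OC/C=C(\I)C[C@@H](O)C=C(C)C
F3 | step 2 | tert-butyl[(1-methoxy-3-methylbuta-1,3-dien-1-yl)oxy]dimethylsilane | C=C(C)C=C(OC)O[Si](C)(C)C(C)(C)C
F4 | step 2 | methyl (2E,5R)-5-hydroxy-3,7-dimethylocta-2,6-dienoate | COC(=O)/C=C(\C)C[C@@H](O)C=C(C)C
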